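**Retrosynthetic overview**

The target is the C2-symmetric 8,8''-biflavone 7,7''-di-O-methylcupressuflavone; the strategic disconnection is the C8–C8'' biaryl bond, which gives two identical genkwanin (5,4'-dihydroxy-7-methoxyflavone) units, so the axis is made by dehydrogenative homocoupling of two complete flavones.
Enabling feature: in ring A of each half the C5 hydroxyl sits in a six-membered chelate with the C4 carbonyl of ring C, and C8 (between C7–OMe and the ring oxygen O1 on C8a) is the carbon para to that C5 oxygen; one-electron oxidation of the chelated C5 phenolate puts radical character on C8, so two C8–H bonds can be joined without prior halogenation or metalation.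
Precursor shaping: the 4'-hydroxyl of ring B is carried through the coupling as a pivalate, so the C5 hydroxyl is the only oxidisable phenol and ring B is electron-poor; methanolysis at the end removes both esters.
Each monomer comes from a symmetric ring A acetophenone and a ring B aldehyde: Claisen–Schmidt condensation forms the C2–C3 bond of the future ring C, iodine/DMSO oxidative cyclisation closes ring C (O1–C2 bond), and benzyl is then exchanged for pivaloyl.
Order: ring C of the monomer (steps 1–2), protecting-group exchange (steps 3–4), C8–C8'' coupling of two flavones (step 5), ester cleavage (step 6); rings A and B are bought.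

Key step: step 5

Assumption: the target SMILES carries no descriptor for the hindered C8–C8'' axis, so the biaryl is planned as the racemate and no control of the axis is attempted.

**Route**

Step 1
Reactants: 1 1-(2,6-dihydroxy-4-methoxyphenyl)ethan-1-one (2',6'-dihydroxy-4'-methoxyacetophenone); 2 4-(benzyloxy)benzaldehyde
Product: 3 (E)-3-[4-(benzyloxy)phenyl]-1-(2,6-dihydroxy-4-methoxyphenyl)prop-2-en-1-one (2',6'-dihydroxychalcone)
Conditions: KOH (50% aq, 10 equiv), EtOH, rt, 48 h; then 2 M HCl, 0 °C
Reagents that add atoms: none
Why: Claisen–Schmidt (crossed aldol) condensation, in which the acetyl enolate of 1 adds to the non-enolisable aldehyde 2 and base-induced dehydration should give the conjugated E-enone; because 1 is symmetric, either ortho hydroxyl can later close ring C to the same flavone.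

Step 2
Reactants: 3 the 2',6'-dihydroxychalcone
Product: 5 2-[4-(benzyloxy)phenyl]-5-hydroxy-7-methoxy-4H-chromen-4-one (4'-O-benzylgenkwanin), via flavanone 4 (not isolated)
Conditions: I2 (10 mol %), DMSO, 130 °C
Reagents that add atoms: none
Why: Iodine-catalysed oxidative cyclisation of a 2'-hydroxychalcone in DMSO, in which 6-endo oxa-Michael closure of ring C gives flavanone 4 and iodine-mediated dehydrogenation (DMSO as terminal oxidant) should give the flavone, the benzyl ether and the chelated phenol being inert.

Step 3
Reactants: 5 4'-O-benzylgenkwanin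
Product: 6 genkwanin (5-hydroxy-2-(4-hydroxyphenyl)-7-methoxy-4H-chromen-4-one)
Conditions: H2 (1 atm), 10% Pd/C, THF–MeOH, rt
Reagents that add atoms: none
Why: Catalytic hydrogenolysis of the benzyl aryl ether, under which the cross-conjugated C2=C3 bond of the flavone and the aryl methyl ether should not be reduced at one atmosphere and room temperature.

Step 4
Reactants: 6 genkwanin
Product: 7 4-(5-hydroxy-7-methoxy-4-oxo-4H-chromen-2-yl)phenyl 2,2-dimethylpropanoate (4'-O-pivaloylgenkwanin)
Conditions: PivCl (1.1 equiv), pyridine, CH2Cl2, 0 °C to rt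
Reagents that add atoms: pivaloyl chloride, CC(C)(C)C(=O)Cl
Why: Chemoselective O-acylation of a phenol with an acid chloride, in which the free 4'-hydroxyl should react while the C5 hydroxyl, hydrogen-bonded to the C4 carbonyl and hindered, stays free; the ester removes the second oxidisable phenol and deactivates ring B for step 5.

Step 5
Reactants: 7 4'-O-pivaloylgenkwanin (two molecules)
Product: 9 4',4'''-di-O-pivaloyl-7,7''-di-O-methylcupressuflavone (the 8,8''-linked dimer of 7), via bis-dienone 8 (not isolated)
Conditions: FeCl3 (anhydrous, 2.5 equiv per 7), 1,4-dioxane, reflux; then 2 M HCl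
Reagents that add atoms: none
Why: FeCl3 binds the C5 phenolate and C4 carbonyl of 7 as a six-membered chelate, inner-sphere electron transfer to trivalent iron gives a ring A phenoxyl radical with spin density at C8 (para to O5), two such units combine C8 to C8'' to give bis-dienone 8, and tautomerisation with loss of the two C8 hydrogens restores both aromatic rings to give 9. The closest known reaction type is the FeCl3-mediated oxidative coupling of chelated ortho-acyl phenols, as used for the C–C dimerisation of 5-hydroxy-7-alkoxyflavones and of ortho-hydroxyacetophenones. No ring is closed in this step. No stereocentre is created, and the tetra-ortho-substituted C8–C8'' axis is formed without control as the racemate, which is all the target asks for. The step needs regioselectivity for C8 over C6 and chemoselectivity for ring A over ring B: C8 is the para position of the oxidised phenol and lies away from the iron-bearing chelate that crowds C6, and the pivalate leaves the C5 hydroxyl as the only phenol while making ring B electron-poor. The amount of FeCl3 is kept close to the two electrons needed per dimer so that the remaining C6 positions of 9 should not couple further.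

Step 6
Reactants: 9 the bis-pivalate dimer
Product: 10 7,7''-di-O-methylcupressuflavone (5,5'-dihydroxy-2,2'-bis(4-hydroxyphenyl)-7,7'-dimethoxy-4H,4'H-[8,8'-bichromene]-4,4'-dione), the target
Conditions: K2CO3 (4 equiv), MeOH–THF, rt; then 1 M HCl
Reagents that add atoms: none
Why: Base-mediated transesterification (methanolysis) of the two aryl pivalates, in which the 4'-phenoxide is a good leaving group and the methyl ethers, the chelated C5 phenols and the biaryl bond should be untouched.

**Compound list**

1 | 1-(2,6-dihydroxy-4-methoxyphenyl)ethan-1-one (2',6'-dihydroxy-4'-methoxyacetophenone) | CC(=O)c1c(O)cc(OC)cc1O | starting material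
2 | 4-(benzyloxy)benzaldehyde | O=Cc1ccc(OCc2ccccc2)cc1 | starting material
3 | (E)-3-[4-(benzyloxy)phenyl]-1-(2,6-dihydroxy-4-methoxyphenyl)prop-2-en-1-one | COc1cc(O)c(C(=O)/C=C/c2ccc(OCc3ccccc3)cc2)c(O)c1 | intermediate
4 | 2-[4-(benzyloxy)phenyl]-5-hydroxy-7-methoxy-2,3-dihydro-4H-chromen-4-one (flavanone, racemic at C2, not isolated) | COc1cc(O)c2c(c1)OC(c1ccc(OCc3ccccc3)cc1)CC2=O | intermediate
5 | 2-[4-(benzyloxy)phenyl]-5-hydroxy-7-methoxy-4H-chromen-4-one (4'-O-benzylgenkwanin) | COc1cc(O)c2c(=O)cc(-c3ccc(OCc4ccccc4)cc3)oc2c1 | intermediate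
6 | genkwanin (5-hydroxy-2-(4-hydroxyphenyl)-7-methoxy-4H-chromen-4-one) | COc1cc(O)c2c(=O)cc(-c3ccc(O)cc3)oc2c1 | intermediate
7 | 4-(5-hydroxy-7-methoxy-4-oxo-4H-chromen-2-yl)phenyl 2,2-dimethylpropanoate (4'-O-pivaloylgenkwanin) | COc1cc(O)c2c(=O)cc(-c3ccc(OC(=O)C(C)(C)C)cc3)oc2c1 | intermediate
8 | C8–C8''-linked bis(8H-chromene-4,5-dione) tautomer of 9 (bis-dienone; the two sp3 carbons C8 and C8'' form without control, all diastereomers tautomerise to 9; not isolated) | COC1=CC(=O)C2=C(OC(c3ccc(OC(=O)C(C)(C)C)cc3)=CC2=O)C1C1C(OC)=CC(=O)C2=C1OC(c1ccc(OC(=O)C(C)(C)C)cc1)=CC2=O | intermediate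
9 | (5,5'-dihydroxy-7,7'-dimethoxy-4,4'-dioxo-4H,4'H-[8,8'-bichromene]-2,2'-diyl)bis(4,1-phenylene) bis(2,2-dimethylpropanoate) (racemic about the C8–C8'' axis) | COc1cc(O)c2c(=O)cc(-c3ccc(OC(=O)C(C)(C)C)cc3)oc2c1-c1c(OC)cc(O)c2c(=O)cc(-c3ccc(OC(=O)C(C)(C)C)cc3)oc12 | intermediate
10 | 7,7''-di-O-methylcupressuflavone (racemic about the C8–C8'' axis) | COc1cc(O)c2c(=O)cc(-c3ccc(O)cc3)oc2c1-c1c(OC)cc(O)c2c(=O)cc(-c3ccc(O)cc3)oc12 | target

**Step count and risks**

Total step count: 6. Longest linear sequence: 6 steps (1 and 2 to 3, 5, 6, 7, 9, 10).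

Steps most likely to fail:

Step 5. The chelated, acyl-substituted phenol may resist oxidation so that conversion stalls, or coupling may also occur at C6 and give 6,8''- and 6,6''-linked isomers that are hard to separate. The fallback sets out from compound 5 and returns at compound 10, replacing steps 3 to 6 by a halide-based homocoupling. Benzylation of the C5 hydroxyl (benzyl bromide, K2CO3, DMF, 80 °C) should give 5-(benzyloxy)-2-[4-(benzyloxy)phenyl]-7-methoxy-4H-chromen-4-one F1. With the C5 oxygen etherified, electrophilic iodination (I2, CF3CO2Ag, CH2Cl2, rt) is expected at C8 and should give 5-(benzyloxy)-2-[4-(benzyloxy)phenyl]-8-iodo-7-methoxy-4H-chromen-4-one F2. Ullmann homocoupling (activated Cu powder, DMF, 150 °C) should then give the tetrabenzyl ether 5,5'-bis(benzyloxy)-2,2'-bis[4-(benzyloxy)phenyl]-7,7'-dimethoxy-4H,4'H-[8,8'-bichromene]-4,4'-dione F3. Hydrogenolysis of the four benzyl ethers (H2, Pd/C, THF–MeOH, rt) should deliver 10.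

Step 1. Enolisation of the doubly deprotonated acetophenone is slow, so the aldehyde may be consumed by Cannizzaro disproportionation and conversion may stay low. The fallback sets out from compound 1 and returns at compound 5, replacing steps 1 and 2 by a diketone route. C-aroylation of the lithium polyanion of 1 (LiHMDS, 4 equiv, THF, −78 to −10 °C; then 4-(benzyloxy)benzoyl chloride, −78 °C to rt; aq HCl) should give 1-[4-(benzyloxy)phenyl]-3-(2,6-dihydroxy-4-methoxyphenyl)propane-1,3-dione F4, the same diketone a Baker–Venkataraman rearrangement would give. Acid-catalysed cyclodehydration (TsOH, toluene, reflux) should close ring C to 5.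

Step 2. Electrophilic iodination of the electron-rich ring A at C6 or C8 may compete with the dehydrogenation. The fallback sets out from compound 3 and returns at compound 5 without any halogen. Base-mediated oxa-Michael ring closure (NaOAc, EtOH, reflux) should give flavanone 4, now isolated. Palladium-catalysed aerobic dehydrogenation (Pd(O2CCF3)2 5 mol %, DMSO, O2 1 atm, AcOH, 80 °C) should then give 5.

Further compounds
F1 | step 5 | 5-(benzyloxy)-2-[4-(benzyloxy)phenyl]-7-methoxy-4H-chromen-4-one | COc1cc(OCc2ccccc2)c2c(=O)cc(-c3ccc(OCc4ccccc4)cc3)oc2c1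
F2 | step 5 | 5-(benzyloxy)-2-[4-(benzyloxy)phenyl]-8-iodo-7-methoxy-4H-chromen-4-one | COc1cc(OCc2ccccc2)c2c(=O)cc(-c3ccc(OCc4ccccc4)cc3)oc2c1I
F3 | step 5 | 5,5'-bis(benzyloxy)-2,2'-bis[4-(benzyloxy)phenyl]-7,7'-dimethoxy-4H,4'H-[8,8'-bichromene]-4,4'-dione (racemic about the axis) | COc1cc(OCc2ccccc2)c2c(=O)cc(-c3ccc(OCc4ccccc4)cc3)oc2c1-c1c(OC)cc(OCc2ccccc2)c2c(=O)cc(-c3ccc(OCc4ccccc4)cc3)oc12
F4 | step 1 | 1-[4-(benzyloxy)phenyl]-3-(2,6-dihydroxy-4-methoxyphenyl)propane-1,3-dione | COc1cc(O)c(C(=O)CC(=O)c2ccc(OCc3ccccc3)cc2)c(O)c1
F0 | step 2 | none | none
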